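## The problem

The target **20** is (R)-4-(2,5-dibromo-1H-indol-3-yl)-4,5-dihydro-1H-imidazol-2-amine. It is a 2,5-dibromoindole whose C3 is joined by one C–C bond to C4 of a 2-aminoimidazoline (ring atoms N1, C2, N3, C4, C5). The two rings share no atom, so the task is to build one carbon, C4, that is bonded to indole C3, N3, C5 and hydrogen. C4 is the only stereocentre and has the R configuration. Nothing else in the molecule can relay chirality to it, so its configuration must come from an external controller and then be carried unchanged to the end. C4 is benzylic to an electron-rich heteroarene and α to nitrogen. With a free indole N–H the ring nitrogen can expel N3 (gramine-type ionisation), so acid on an unprotected indole threatens racemisation. The two C–Br bonds exclude hydrogenolysis, dissolving metals and late zerovalent palladium, and the 2-bromoindole tolerates neither aqueous acid nor organometallic steps. The cyclic guanidine is strongly basic and nucleophilic and must stay masked until the last step. The enabling feature is that C4 carries three different bonds at once. Indole C3 can arrive as a carbon nucleophile on boron, N3 as an amine, and C4–C5 as glyoxylic acid whose carboxyl is the latent C5.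

## Retrosynthesis

**Guanidine unmasking.** No skeletal bond is cut between **20** and its bis-Boc derivative **19**. Boc is chosen because it is removed by anhydrous acid, which leaves both C–Br bonds alone, whereas benzyl-type groups would need hydrogenolysis. The forward step must avoid water (2-bromoindole) and must not ionise C4.

**C2–Br bond.** Cutting the C2–Br bond of **19** gives the N–H indole **18**, and this in turn is the detosylated form of **17**. Bromine is placed late because a 2,5-dibromoindol-3-yl boron reagent would be hindered and electron-poor in the aryl-transfer step, and a C2–Br bond would not survive magnesium chemistry. The forward reactions must brominate C2 selectively on a C3-blocked indole and remove the sulfonyl group without harming the acylguanidine.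

**N1–C5 bond.** Cutting N1–C5 of **17** gives the acyclic hydroxyethyl guanidine **16**, closed forward by an intramolecular Mitsunobu reaction. The neighbouring option, a 1,2-diamine closed with a one-carbon electrophile, needs C5 converted to an amine first and costs two more steps. Cutting C2–N3 of **16** then gives the amino alcohol **14** and the guanylating reagent **15**.

**Functional group changes.** The amine **14** comes from the sulfinamide **13**, and **13** from reduction of the carboxylic acid **12**. Compound **12** is an indol-3-ylglycine in which C5 is still a carboxyl and N3 carries the chiral sulfinyl group. These steps must not enolise or ionise C4.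

**Indole C3–C4 and C4–N3 bonds (key cut).** Compound **12** is divided into the boronic acid **7**, glyoxylic acid monohydrate **8** and (R)-tert-butanesulfinamide **9**. The imino acid **10** and its boronate complex **11** are transient. A two-component Friedel–Crafts addition would need an electron-rich N–H indole, which leaves C4 prone to ionisation. Ipso transfer from boron works on the N-tosyl indole and fixes the site as C3. The free carboxyl both carries C5 and organises the transfer. The forward reaction must give facial control from sulfur and must transfer the aryl group faster than the C–B bond is protonated.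

**C3–B bond.** The boronic acid **7** comes from the iodide **3** and triisopropyl borate **4**, through the magnesium species **5** and the borate **6**. Iodide **3** comes from 5-bromoindole **1** by C3 iodination (via **2**) and N-tosylation. The tosyl group makes the exchange clean, stabilises the boronic acid and damps ionisation at C4 through all acidic steps.

## Roads not taken

**Alternative 1:** Here the 2-bromoindole is read as the enol bromide of an oxindole and the aminoimidazoline as an activated cyclic urea, and the indole C3–C3a bond is cut.
- **Key step:** the 2-iodoanilide **A1** would cyclise through its amide enolate with Pd(OAc)2, tricyclohexylphosphine and NaOtBu, after insertion of zerovalent palladium into the C–I bond. The product is oxindole **A2** as a C3 epimer mixture, which is harmless because C3 later becomes sp2. POBr3 would then activate both carbonyl groups.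
- **Merits:** the stereocentre comes from the amino-acid pool, the C2 bromine is placed by construction, and no indolyl organometallic is needed.
- **Weak points:** the enolate sits β to the urea nitrogen on C4, so base-induced loss of that nitrogen threatens ring and stereocentre. The urea N–H groups can compete for arylpalladium, and palladium must tell C–I from C–Br. Hot POBr3, then amination beside a 2-bromoindole, then removal of a 4-methoxybenzyl group from indole nitrogen are all harsh on an ionisable C4–N bond.
- **Comparison:** this road is better in the origin of chirality and in the placement of the C2 bromine. The chosen plan sets against it mild conditions once C4 exists, a protecting-group set of tosyl and Boc only, and a shorter sequence.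

**Alternative 2:** N3–C4 and indole C3–C3a are cut together.
- **Key step:** zerovalent palladium inserts into a C–I bond, then the urea nitrogen and the aryl group add syn across an (E)-alkene. This gives **A3**, with imidazolidinone and indoline rings closed at once.
- **Merits:** two rings, two bonds and two stereocentres form in one step. That is more complexity per step than the Petasis reaction, which closes no ring.
- **Weak points:** the precursor is achiral, so absolute configuration would rest on a chiral ligand in a domino process with no close precedent for this substrate type. The indoline C3 stereocentre is made only to be destroyed by dehydrogenation, and that oxidation must spare benzylic C4. The urea must still be converted to the aminoimidazoline, two N-aryl or N-benzyl groups need oxidative or strongly acidic removal beside an indole, and C2 bromination remains.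
- **Comparison:** the chosen plan forms fewer bonds in its key step. It compensates with reliable auxiliary control, no wasted stereocentre and a much lighter end-game.

**Alternative 3:** indole C3–C3a and N1–C2 are cut.
- **Key step:** Pd(OAc)2 couples aniline **A4** with the chiral-pool silyl alkyne **A5** (Larock heteroannulation) to give **A6**, with silicon at C2.
- **Merits:** the stereocentre is bought, not induced. The C2 silyl group is a placeholder for ipso bromodesilylation, so the bromine position is not a selectivity question. The indole needs no N-protection, and **A6** is a masked form of the same amino alcohol as **14**. In these three respects this road is as good as or better than the chosen one.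
- **Weak points:** palladium at high temperature must insert into C–I and leave C–Br. The bulky α-branched silyl alkyne should insert slowly. Unmasking the amino alcohol needs acid on a free N–H indole, where ionisation at C4 is easiest and where C2–Si is prone to protodesilylation. Bromodesilylation would therefore have to come first, and the acid-sensitive 2-bromoindole would be carried through four further steps.
- **Comparison:** the chosen plan sets against it the tosyl group that suppresses ionisation at C4 in every acidic step, no palladium beside C–Br, a cheap indole start, and bromination only after all but one manipulation.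

Key step: step 3

Assumption: the indolyl group is taken to add to the face of the s-cis N-sulfinyl imine remote from the tert-butyl group, which for (R)-sulfur corresponds to (R) at carbon; the descriptors of **12** follow this model.

## Route

Step 1
Reactants: 1 5-bromo-1H-indole
Product: 3 5-bromo-3-iodo-1-tosyl-1H-indole, via 5-bromo-3-iodo-1H-indole 2 (not isolated)
Conditions: I2, KOH, DMF, rt; then TsCl, 0 °C to rt
Reagents that add atoms: iodine, II; 4-methylbenzenesulfonyl chloride, Cc1ccc(cc1)S(=O)(=O)Cl
Why: Electrophilic iodination of the indolide goes to C3, the most nucleophilic carbon; the sensitive 3-iodoindole is N-sulfonylated in the same basic pot, so it is never isolated.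

Step 2
Reactants: 3 5-bromo-3-iodo-1-tosyl-1H-indole; 4 triisopropyl borate
Product: 7 (5-bromo-1-tosyl-1H-indol-3-yl)boronic acid, via (5-bromo-1-tosylindol-3-yl)magnesium chloride 5 (not isolated), via chloromagnesium triisopropoxy(indol-3-yl)borate 6 (not isolated)
Conditions: i-PrMgCl·LiCl, THF, −40 °C; then 4, −40 to 0 °C; 1 M aq. HCl, 0 °C
Reagents that add atoms: water, O
Why: Iodine–magnesium exchange at the sulfonyl-activated C3–I bond is much faster than exchange at the C5 bromide, and the C3-magnesiated N-sulfonylindole should not migrate to C2 at this temperature; borate trapping and mild hydrolysis give the boronic acid.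

Step 3
Reactants: 7 (5-bromo-1-tosyl-1H-indol-3-yl)boronic acid; 8 glyoxylic acid monohydrate; 9 (R)-2-methylpropane-2-sulfinamide
Product: 12 (R)-2-(5-bromo-1-tosyl-1H-indol-3-yl)-2-{[(R)-tert-butylsulfinyl]amino}acetic acid, via (R)-N-sulfinyl iminoacetic acid 10 (not isolated), via acyloxyboronate ate complex 11 (not isolated)
Conditions: InBr3 (20 mol%), 4 Å molecular sieves, CH2Cl2, rt
Reagents that add atoms: none
Why: This is the Petasis borono-Mannich reaction in its known sulfinamide, glyoxylic acid and InBr3 variant, here with an N-sulfonyl indol-3-ylboronic acid as the boron component. InBr3 promotes condensation of 9 with 8 to the (E)-N-sulfinyl imino acid 10, which forms the C4–N3 bond; the carboxyl oxygen then binds boron of 7 to give the tetracoordinate boronate 11. Within 11 the indolyl group migrates from boron to the imine carbon through a five-membered cyclic transition state, forming the indole C3–C4 bond at the ipso carbon only. No ring is closed. The new stereocentre C4 is controlled by the sulfur stereocentre: in the s-cis sulfinyl imine the tert-butyl group covers one face and the aryl group is delivered to the other, which should give (R) at carbon, and any minor diastereomer should be separable at 12 or 13. The step needs aryl transfer to outrun protonolysis of the C–B bond and needs reaction at C3 only; the tosyl group slows protonolysis and rules out a direct Friedel–Crafts path, and ipso transfer fixes the site. The C5 bromide and the sulfonamide are spectators under these mildly acidic conditions.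

Step 4
Reactants: 12 (R)-2-(5-bromo-1-tosyl-1H-indol-3-yl)-2-{[(R)-tert-butylsulfinyl]amino}acetic acid
Product: 13 (R)-N-[(R)-1-(5-bromo-1-tosyl-1H-indol-3-yl)-2-hydroxyethyl]-2-methylpropane-2-sulfinamide
Conditions: BH3·SMe2, THF, 0 °C to rt; then MeOH
Reagents that add atoms: none
Why: Borane reduces the free carboxylic acid through its acyloxyborane without any base, so the arylglycine centre is not enolised; sulfinamide, N-sulfonyl indole and aryl bromide should be inert to borane at this temperature.

Step 5
Reactants: 13 (R)-N-[(R)-1-(5-bromo-1-tosyl-1H-indol-3-yl)-2-hydroxyethyl]-2-methylpropane-2-sulfinamide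
Product: 14 (R)-2-amino-2-(5-bromo-1-tosyl-1H-indol-3-yl)ethan-1-ol
Conditions: HCl (4 M in dioxane), MeOH, 0 °C to rt; then aq. NaHCO3
Reagents that add atoms: none
Why: Acid methanolysis of the S–N bond is the standard removal of a tert-butanesulfinyl group; the tosyl group withholds the indole nitrogen lone pair, so the ammonium group should not be expelled from C4.

Step 6
Reactants: 14 (R)-2-amino-2-(5-bromo-1-tosyl-1H-indol-3-yl)ethan-1-ol; 15 N,N'-bis(tert-butoxycarbonyl)-N''-(trifluoromethylsulfonyl)guanidine
Product: 16 N-[(R)-1-(5-bromo-1-tosyl-1H-indol-3-yl)-2-hydroxyethyl]-N',N''-bis(tert-butoxycarbonyl)guanidine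
Conditions: Et3N, CH2Cl2, rt
Reagents that add atoms: none
Why: Guanylation of a primary amine by addition–elimination on the triflylguanidine, with triflamide as leaving group; the reagent is reactive enough for an α-branched amine and the hydroxyl group does not compete.

Step 7
Reactants: 16 N-[(R)-1-(5-bromo-1-tosyl-1H-indol-3-yl)-2-hydroxyethyl]-N',N''-bis(tert-butoxycarbonyl)guanidine
Product: 17 tert-butyl (R)-4-(5-bromo-1-tosyl-1H-indol-3-yl)-2-[(tert-butoxycarbonyl)imino]imidazolidine-1-carboxylate
Conditions: PPh3, DIAD, THF, 0 °C to rt
Reagents that add atoms: none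
Why: Intramolecular Mitsunobu N-alkylation: the acidic Boc-N–H of the guanidine displaces the primary oxyphosphonium group in a 5-exo-tet closure that forms N1–C5; C4 is not a reacting centre, so its configuration is retained.

Step 8
Reactants: 17 tert-butyl (R)-4-(5-bromo-1-tosyl-1H-indol-3-yl)-2-[(tert-butoxycarbonyl)imino]imidazolidine-1-carboxylate
Product: 18 tert-butyl (R)-4-(5-bromo-1H-indol-3-yl)-2-[(tert-butoxycarbonyl)imino]imidazolidine-1-carboxylate
Conditions: Cs2CO3, THF/MeOH (2:1), rt
Reagents that add atoms: none
Why: Methoxide attacks sulfur and releases the bromoindolide, a nucleophilic desulfonylation that runs at room temperature for electron-poor indoles; the acylguanidine N–H is deprotonated first, which should disfavour loss of N3 from C4.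

Step 9
Reactants: 18 tert-butyl (R)-4-(5-bromo-1H-indol-3-yl)-2-[(tert-butoxycarbonyl)imino]imidazolidine-1-carboxylate
Product: 19 tert-butyl (R)-4-(2,5-dibromo-1H-indol-3-yl)-2-[(tert-butoxycarbonyl)imino]imidazolidine-1-carboxylate
Conditions: NBS (1.0 equiv), CH2Cl2, −20 to 0 °C, dark
Reagents that add atoms: N-bromosuccinimide, O=C1CCC(=O)N1Br
Why: Electrophilic bromination of a 3-substituted N–H indole gives the 2-bromoindole through the 3-bromoindolenine and a 1,2-shift; the C5 bromine deactivates the benzo ring and the two Boc groups keep the guanidine from reacting.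

Step 10
Reactants: 19 tert-butyl (R)-4-(2,5-dibromo-1H-indol-3-yl)-2-[(tert-butoxycarbonyl)imino]imidazolidine-1-carboxylate
Product: 20 (R)-4-(2,5-dibromo-1H-indol-3-yl)-4,5-dihydro-1H-imidazol-2-amine
Conditions: TFA, CH2Cl2, 0 °C to rt; then hydroxide-form anion-exchange resin, MeOH
Reagents that add atoms: none
Why: Acidolysis removes both Boc carbamates; anhydrous acid spares the 2-bromoindole, and the protonated guanidinium is a poor leaving group, so C4 should keep its configuration.

## Compound list

1 | 5-bromo-1H-indole | Brc1ccc2[nH]ccc2c1 | starting material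
2 | 5-bromo-3-iodo-1H-indole | Ic1c[nH]c2ccc(Br)cc12 | intermediate
3 | 5-bromo-3-iodo-1-tosyl-1H-indole | Ic1cn(S(=O)(=O)c2ccc(C)cc2)c2ccc(Br)cc12 | intermediate
4 | triisopropyl borate | CC(C)OB(OC(C)C)OC(C)C | starting material
5 | (5-bromo-1-tosyl-1H-indol-3-yl)magnesium chloride | Cl[Mg]c1cn(S(=O)(=O)c2ccc(C)cc2)c2ccc(Br)cc12 | intermediate
6 | chloromagnesium (5-bromo-1-tosyl-1H-indol-3-yl)triisopropoxyborate | CC(C)O[B-](OC(C)C)(OC(C)C)c1cn(S(=O)(=O)c2ccc(C)cc2)c2ccc(Br)cc12.[Mg+]Cl | intermediate
7 | (5-bromo-1-tosyl-1H-indol-3-yl)boronic acid | OB(O)c1cn(S(=O)(=O)c2ccc(C)cc2)c2ccc(Br)cc12 | intermediate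
8 | glyoxylic acid monohydrate | OC(O)C(=O)O | starting material
9 | (R)-2-methylpropane-2-sulfinamide | CC(C)(C)[S@](N)=O | starting material
10 | (R,E)-2-[(tert-butylsulfinyl)imino]acetic acid | CC(C)(C)[S@@](=O)/N=C/C(=O)O | intermediate
11 | zwitterionic boronate of 10 and 7: [(E)-2-{[(R)-tert-butylsulfinyl]iminio}acetoxy](5-bromo-1-tosyl-1H-indol-3-yl)dihydroxyborate | CC(C)(C)[S@@](=O)/[NH+]=C/C(=O)O[B-](O)(O)c1cn(S(=O)(=O)c2ccc(C)cc2)c2ccc(Br)cc12 | intermediate
12 | (R)-2-(5-bromo-1-tosyl-1H-indol-3-yl)-2-{[(R)-tert-butylsulfinyl]amino}acetic acid | CC(C)(C)[S@@](=O)N[C@H](c1cn(S(=O)(=O)c2ccc(C)cc2)c2ccc(Br)cc12)C(=O)O | intermediate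
13 | (R)-N-[(R)-1-(5-bromo-1-tosyl-1H-indol-3-yl)-2-hydroxyethyl]-2-methylpropane-2-sulfinamide | CC(C)(C)[S@@](=O)N[C@H](c1cn(S(=O)(=O)c2ccc(C)cc2)c2ccc(Br)cc12)CO | intermediate
14 | (R)-2-amino-2-(5-bromo-1-tosyl-1H-indol-3-yl)ethan-1-ol | N[C@H](c1cn(S(=O)(=O)c2ccc(C)cc2)c2ccc(Br)cc12)CO | intermediate
15 | N,N'-bis(tert-butoxycarbonyl)-N''-(trifluoromethylsulfonyl)guanidine | CC(C)(C)OC(=O)NC(=NS(=O)(=O)C(F)(F)F)NC(=O)OC(C)(C)C | starting material
16 | N-[(R)-1-(5-bromo-1-tosyl-1H-indol-3-yl)-2-hydroxyethyl]-N',N''-bis(tert-butoxycarbonyl)guanidine | CC(C)(C)OC(=O)NC(=NC(=O)OC(C)(C)C)N[C@H](c1cn(S(=O)(=O)c2ccc(C)cc2)c2ccc(Br)cc12)CO | intermediate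
17 | tert-butyl (R)-4-(5-bromo-1-tosyl-1H-indol-3-yl)-2-[(tert-butoxycarbonyl)imino]imidazolidine-1-carboxylate | CC(C)(C)OC(=O)N=C1N[C@H](c2cn(S(=O)(=O)c3ccc(C)cc3)c3ccc(Br)cc23)CN1C(=O)OC(C)(C)C | intermediate
18 | tert-butyl (R)-4-(5-bromo-1H-indol-3-yl)-2-[(tert-butoxycarbonyl)imino]imidazolidine-1-carboxylate | CC(C)(C)OC(=O)N=C1N[C@H](c2c[nH]c3ccc(Br)cc23)CN1C(=O)OC(C)(C)C | intermediate
19 | tert-butyl (R)-4-(2,5-dibromo-1H-indol-3-yl)-2-[(tert-butoxycarbonyl)imino]imidazolidine-1-carboxylate | CC(C)(C)OC(=O)N=C1N[C@H](c2c(Br)[nH]c3ccc(Br)cc23)CN1C(=O)OC(C)(C)C | intermediate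
20 | (R)-4-(2,5-dibromo-1H-indol-3-yl)-4,5-dihydro-1H-imidazol-2-amine | NC1=N[C@H](c2c(Br)[nH]c3ccc(Br)cc23)CN1 | target

## Step count and least certain steps

Total step count: 10. Longest linear sequence: 10 steps, from **1** to **20**.

**Step 3 (key step).**
- **Risk:** aryl transfer from the electron-poor N-sulfonyl indolylboron centre may be slow. Protonolysis of the C–B bond in the acidic medium could then outrun C–C bond formation, and facial control by sulfur could be incomplete.
- **Fallback:** the same two bonds at C4 are formed in two stages under near-neutral conditions. It sets out from **7** and **9**. Compound **9** is condensed with ethyl glyoxylate (CuSO4, CH2Cl2) to ethyl (R,E)-2-[(tert-butylsulfinyl)imino]acetate F1. Boronic acid **7** is added to F1 with Rh(acac)(C8H14)2 and 1,2-bis(diphenylphosphino)benzene in dioxane at 70 °C, a known addition of arylboronic acids to N-sulfinyl imino esters by monovalent rhodium. This gives ethyl (R)-2-(5-bromo-1-tosyl-1H-indol-3-yl)-2-{[(R)-tert-butylsulfinyl]amino}acetate F2. LiBH4 in THF reduces F2 to **13**, where the route is rejoined and step 4 is no longer needed.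

**Step 9.**
- **Risk:** the bromonium source attacks C3, and the resulting indolenine may lose the side chain instead of shifting bromine to C2. Over-bromination and oxidative hydrolysis on work-up are further risks.
- **Fallback:** a route that avoids electrophilic attack on the indole π system. It sets out from **18**. C–H borylation with [Ir(OMe)(C8H12)]2, 4,4'-di-tert-butyl-2,2'-bipyridine and B2pin2 in THF at 60 °C is selective for C2 of N–H indoles. It gives tert-butyl (R)-4-[5-bromo-2-(4,4,5,5-tetramethyl-1,3,2-dioxaborolan-2-yl)-1H-indol-3-yl]-2-[(tert-butoxycarbonyl)imino]imidazolidine-1-carboxylate F3. Bromodeboronation of F3 with CuBr2 in MeOH/H2O returns to the route at **19**.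

**Step 8.**
- **Risk:** methoxide may cause partial loss or migration of a Boc group of the acylguanidine. Base-induced ionisation at C4 may set in once the indole nitrogen is free.
- **Fallback:** the order of deprotection is reversed. It sets out from **17**. TFA in CH2Cl2 gives (R)-4-(5-bromo-1-tosyl-1H-indol-3-yl)-4,5-dihydro-1H-imidazol-2-amine F4. Cs2CO3 in MeOH/THF at 60 °C, now with no carbamate to lose, gives (R)-4-(5-bromo-1H-indol-3-yl)-4,5-dihydro-1H-imidazol-2-amine F5. NBS in TFA at 0 °C brominates C2 of F5 as its guanidinium salt and returns to the route at **20**, replacing steps 8 to 10.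

**Step 2.**
- **Risk:** exchange at the C5 bromide or migration of the metal to C2 on warming, and loss of boron during the acidic hydrolysis.
- **Fallback:** the carbanion is avoided. It sets out from **3**. Borylation with PdCl2(dppf), Et3N and pinacolborane in dioxane at 80 °C relies on the faster insertion of zerovalent palladium into C–I than into C–Br. It gives 5-bromo-3-(4,4,5,5-tetramethyl-1,3,2-dioxaborolan-2-yl)-1-tosyl-1H-indole F6. Oxidative cleavage of the pinacol ester of F6 with NaIO4 and NH4OAc in acetone/H2O returns to the route at **7**.

**Step 7.**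
- **Risk:** the activated alcohol may be intercepted by the reduced azodicarboxylate or may eliminate before the guanidine closes the ring.
- **Fallback:** the redox condensation is replaced by a stepwise sulfonate displacement. It sets out from **16**. MsCl and Et3N in CH2Cl2 at 0 °C give (R)-2-(5-bromo-1-tosyl-1H-indol-3-yl)-2-[N',N''-bis(tert-butoxycarbonyl)guanidino]ethyl methanesulfonate F7. K2CO3 in MeCN at 50 °C closes the ring from F7 and returns to the route at **17**.

## Further compounds

F1 | step 3 | ethyl (R,E)-2-[(tert-butylsulfinyl)imino]acetate | CC(C)(C)[S@@](=O)/N=C/C(=O)OCC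
F2 | step 3 | ethyl (R)-2-(5-bromo-1-tosyl-1H-indol-3-yl)-2-{[(R)-tert-butylsulfinyl]amino}acetate | CC(C)(C)[S@@](=O)N[C@H](c1cn(S(=O)(=O)c2ccc(C)cc2)c2ccc(Br)cc12)C(=O)OCC
F3 | step 9 | tert-butyl (R)-4-[5-bromo-2-(4,4,5,5-tetramethyl-1,3,2-dioxaborolan-2-yl)-1H-indol-3-yl]-2-[(tert-butoxycarbonyl)imino]imidazolidine-1-carboxylate | CC(C)(C)OC(=O)N=C1N[C@H](c2c(B3OC(C)(C)C(C)(C)O3)[nH]c3ccc(Br)cc23)CN1C(=O)OC(C)(C)C
F4 | step 8 | (R)-4-(5-bromo-1-tosyl-1H-indol-3-yl)-4,5-dihydro-1H-imidazol-2-amine | NC1=N[C@H](c2cn(S(=O)(=O)c3ccc(C)cc3)c3ccc(Br)cc23)CN1
F5 | step 8 | (R)-4-(5-bromo-1H-indol-3-yl)-4,5-dihydro-1H-imidazol-2-amine | NC1=N[C@H](c2c[nH]c3ccc(Br)cc23)CN1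
F6 | step 2 | 5-bromo-3-(4,4,5,5-tetramethyl-1,3,2-dioxaborolan-2-yl)-1-tosyl-1H-indole | CC1(C)OB(OC1(C)C)c1cn(S(=O)(=O)c2ccc(C)cc2)c2ccc(Br)cc12
F7 | step 7 | (R)-2-(5-bromo-1-tosyl-1H-indol-3-yl)-2-[N',N''-bis(tert-butoxycarbonyl)guanidino]ethyl methanesulfonate | CC(C)(C)OC(=O)NC(=NC(=O)OC(C)(C)C)N[C@H](c1cn(S(=O)(=O)c2ccc(C)cc2)c2ccc(Br)cc12)COS(C)(=O)=O
A1 | alternative 1 | (R)-N-(4-bromo-2-iodophenyl)-N-(4-methoxybenzyl)-2-(2-oxoimidazolidin-4-yl)acetamide | O=C1N[C@H](CC(=O)N(Cc2ccc(OC)cc2)c2ccc(Br)cc2I)CN1
A2 | alternative 1 | 5-bromo-1-(4-methoxybenzyl)-3-[(R)-2-oxoimidazolidin-4-yl]indolin-2-one, mixture of C3 epimers | O=C1N[C@H](C2C(=O)N(Cc3ccc(OC)cc3)c3ccc(Br)cc23)CN1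
A3 | alternative 2 | tert-butyl (3S)-5-bromo-3-[(4R)-1-(4-methoxybenzyl)-3-(4-methoxyphenyl)-2-oxoimidazolidin-4-yl]indoline-1-carboxylate | COc1ccc(CN2C[C@H](N(C2=O)c2ccc(OC)cc2)[C@@H]2CN(C(=O)OC(C)(C)C)c3ccc(Br)cc23)cc1
A4 | alternative 3 | 4-bromo-2-iodoaniline | Nc1ccc(Br)cc1I
A5 | alternative 3 | tert-butyl (R)-2,2-dimethyl-4-[(triethylsilyl)ethynyl]oxazolidine-3-carboxylate | CC(C)(C)OC(=O)N1[C@H](C#C[Si](CC)(CC)CC)COC1(C)C
A6 | alternative 3 | tert-butyl (R)-4-[5-bromo-2-(triethylsilyl)-1H-indol-3-yl]-2,2-dimethyloxazolidine-3-carboxylate | CC(C)(C)OC(=O)N1[C@H](c2c([Si](CC)(CC)CC)[nH]c3ccc(Br)cc23)COC1(C)C
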